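Percent of the electrophile charged is the unit of what follows, and two chemists disagree on how much of it stands as target in the flask at 6.0 min.

| flask | electrophile | nucleophile | remark | time |
|---|---|---|---|---|
| summer | 0.065 M | 0.143 M (fed, over 4.0 min) | run made earlier; the fed solution adds 0.20 times the starting volume |  |
| dawn | 0.098 M | 0.143 M (fed, over 4.0 min) | run made earlier; the fed solution adds 0.20 times the starting volume |  |
| dusk | 0.13 M | 0.21 M (fed, over 4.0 min) | run made earlier; the fed solution adds 0.20 times the starting volume |  |
| flask | 0.13 M | 0.143 M (fed, over 4.0 min) | the fed solution adds 0.20 times the starting volume | 6.0 min |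

- summer (time / min: target / %, electrophile / %): 1.33: 10.6, 87.9; 2.50: 31.7, 69.8; 4.00: 54.1, 45.5; 5.00: 67.5, 33.0; 6.00: 74.4, 27.5; 8.00: 80.6, 17.6
- dawn (time / min: target / %, electrophile / %): 0.500: 2.3, 96.4; 1.00: 6.0, 94.9; 1.50: 12.1, 86.9; 2.50: 26.3, 73.5; 4.00: 45.5, 54.2; 8.00: 66.7, 31.7
- dusk (time / min: target / %, electrophile / %): 1.33: 13.0, 85.2; 3.00: 39.2, 60.3; 4.00: 53.3, 46.9; 6.00: 70.4, 28.2; 8.00: 76.4, 24.0

(standard deviation of a reading: 1 percentage point)

- charges are per starting volume, the dose included; the dosed solution carries all of it

1. target present at 6.0 min, in percent of the electrophile charged
2. electrophile present at 6.0 min, in percent of the electrophile charged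

The first chemist counts in half-lives of the electrophile. The summer run has 27.5% electrophile left at 6.00 min, which is 1.86 half-lives. The flask gets the same nucleophile feed, so she expects the same count and about 74.4% target, although it holds twice the electrophile of the summer run.

The second chemist objects that the dawn run, on the same feed, has 45.5% target at 4.00 min, less than the 54.1% of the summer run, so the count shifts with the electrophile charged. At 8.00 min the dawn run has 2.19 nucleophile charged per target made, and the dusk run at 8.00 min has 2.11. He therefore takes two nucleophile per target. The flask's charge then gives 55.0%, the two-for-one mark, meaning the target at which two nucleophile per target equal the whole nucleophile charge. On his count nucleophile is the limiting reagent of this flask despite its 1.10 equivalents, since the mark is less than 100%.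

The first chemist keeps the summer run, whose mark of 110% is more than 100%, so on the two-for-one count the charge there covers the electrophile and half-lives remain the tool.

The dusk run, with the flask's electrophile, stood at 87.2% of its mark at 6.00 min. So I side with the second chemist and expect about 47.9% target in the flask. The forecast, 54% target and 45% electrophile, is higher than my figure and rests on a rate that falls as target builds, which “looks like product inhibition”.

The flask gives 51.1% target and 48.9% electrophile at 6.0 min.

    electrophile + nucleophile → acid set free + target (k = 0.0898 M⁻¹ s⁻¹)
    nucleophile + acid set free ⇌ protonated nucleophile, settled at all times (K = 3310 M⁻¹)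
    acid set free → by-product carried off (k = 0.00691 s⁻¹)

At that time the flask still holds 49% of its electrophile but a smaller part of its nucleophile unbound, 9.2%, with 0.0529 M standing as protonated nucleophile. Each target comes with one acid set free, and protonated nucleophile is that acid bound to a second nucleophile. The flask's target lies 3.9 percentage points under its mark of 55.0%. A neighbour flask charged with 0.036 M nucleophile has a mark of 13.8%, and at 6.00 min it holds 14.4% target.

The data are calculated on assumed constants.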